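**Plan**
Numbering: chroman O1, spiro C2, C3, C4, C4a, C5–C8, C8a; pinane atoms primed.
Feature and first cut: the ring C4a–C5(=O)–C6(CH3)2–C7(=O)–C8(CH3)2–C8a, with its C4a=C8a enol ether to O1, is a phloroglucinol mono-ether that has been C-methylated twice at C6 and twice at C8 and thereby dearomatised. The four C–CH3 bonds are therefore cut first, back to the aromatic chroman-5,7-diol.
Further cuts: the two O-benzyl groups; then O1–C2 and C3–C4 together (o-quinone methide plus the exocyclic alkene of (+)-β-pinene); then C4–CH(CH3)2 and C4–C4a (Grignard addition, ortho-formylation of a 3,5-dialkoxyphenol).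
Forward order: the benzene ring and the pinane bicycle are bought; the dihydropyran ring is the only ring closed (step 3); the arene becomes the dione ring in the last step.
Stereochemistry: C1' and C5' come from (1R,5R)-β-pinene; C2 (S) from addition to the alkene face anti to the gem-dimethyl bridge; C4 (R) from the endo/exo mode of the cycloaddition, the 4-epimer being removed by chromatography.

Key step: step 5

Assumption: (1R,5R)-(+)-β-pinene is bought as such (it is offered commercially, though less widely than its enantiomer); the order in which C6 and C8 take up their methyl groups in step 5 is not known in advance, so one representative sequence of intermediates is numbered.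

**Step 1**
Reactants: 1 3,5-bis(benzyloxy)phenol; 2 paraformaldehyde
Product: 4 2,4-bis(benzyloxy)-6-hydroxybenzaldehyde, via salicyl alcohol 3 (not isolated)
Conditions: MgCl2, Et3N, (CH2O)n, MeCN, reflux; 1 M HCl work-up
Reagents that add atoms: formaldehyde (from paraformaldehyde 2), C=O
Why: Magnesium-mediated ortho-formylation (Casnati–Skattebøl): the magnesium phenoxide delivers formaldehyde to the ortho carbon through a chelate, the resulting salicyl alkoxide 3 is oxidised by hydride transfer to a second formaldehyde, and because the two ortho positions are equivalent and the carbon between the two benzyloxy groups has no chelating oxygen a single aldehyde should result.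

**Step 2**
Reactants: 4 2,4-bis(benzyloxy)-6-hydroxybenzaldehyde; 5 isopropylmagnesium chloride
Product: 6 rac-3,5-bis(benzyloxy)-2-(1-hydroxy-2-methylpropyl)phenol
Conditions: i-PrMgCl (3 equiv), anhydrous CeCl3, THF, −78 to 0 °C; sat. NH4Cl; used without acidic contact
Reagents that add atoms: isopropylmagnesium chloride 5, CC(C)[Mg]Cl
Why: Organocerium 1,2-addition to the aldehyde after deprotonation of the phenol by the first equivalent, cerium suppressing β-hydride reduction by the secondary Grignard reagent; the carbinol centre is formed racemic, which is harmless because it becomes sp2 in step 3.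

**Step 3**
Reactants: 6 rac-3,5-bis(benzyloxy)-2-(1-hydroxy-2-methylpropyl)phenol; 7 (1R,5R)-(+)-β-pinene
Product: 9 (2S,4R,1'S,5'R)-5,7-bis(benzyloxy)-4-isopropyl-6',6'-dimethylspiro[chromane-2,2'-bicyclo[3.1.1]heptane], via o-quinone methide 8 (not isolated)
Conditions: 7 (4 equiv, excess recovered), toluene, 150 °C, sealed tube; chromatographic separation of the C4 epimers
Reagents that add atoms: (+)-β-pinene 7, C=C1CC[C@@H]2C[C@H]1C2(C)C
Why: Thermal dehydration of the o-hydroxybenzyl alcohol gives the E-o-quinone methide 8, which should add to the 1,1-disubstituted alkene of 7 in an inverse-electron-demand hetero-Diels–Alder reaction with O1 bonding to the more substituted alkene carbon (spiro C2) and the methide carbon to the CH2 terminus; attack on the alkene face anti to the gem-dimethyl bridge sets C2 (S), and the transition state with the C1' bridgehead endo sets C4 (R), the exo mode giving the 4-epimer that is separated.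

**Step 4**
Reactants: 9 (2S,4R,1'S,5'R)-5,7-bis(benzyloxy)-4-isopropyl-6',6'-dimethylspiro[chromane-2,2'-bicyclo[3.1.1]heptane]
Product: 10 (2S,4R,1'S,5'R)-4-isopropyl-6',6'-dimethylspiro[chromane-2,2'-bicyclo[3.1.1]heptane]-5,7-diol
Conditions: H2 (1 atm), 10% Pd/C, EtOAc–MeOH, rt; kept under argon and used promptly
Reagents that add atoms: none
Why: Hydrogenolysis of the two benzyl aryl ethers under neutral conditions; the O1–C2 tertiary alkyl aryl ether is not benzylic and the saturated pinane with its cyclobutane is inert to Pd/C and hydrogen at room temperature, so no stereocentre is touched.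

**Step 5**
Reactants: 10 (2S,4R,1'S,5'R)-4-isopropyl-6',6'-dimethylspiro[chromane-2,2'-bicyclo[3.1.1]heptane]-5,7-diol; 11 iodomethane
Product: 15 (2S,4R,1'S,5'R)-4-isopropyl-6,6,8,8,6',6'-hexamethyl-3,4-dihydrospiro[chromene-2,2'-bicyclo[3.1.1]heptane]-5,7(6H,8H)-dione (target), via 6-methyl diol 12 (not isolated), via 6,8-dimethyl diol 13 (not isolated), via 6,6,8-trimethyl enol 14 (not isolated)
Conditions: NaOMe (8 equiv), MeI (12 equiv), degassed MeOH, 0 °C to reflux, Ar; chromatography
Reagents that add atoms: iodomethane 11, CI
Why: Methoxide turns the two phenols into phenoxides, which attack iodomethane through carbon (SN2 at CH3–I) at C6 and C8, the ring carbons ortho/para to both O5 and O7; after the first methyl at each carbon the ring re-aromatises by proton loss (12, 13), the second methylation at C6 gives the non-aromatic vinylogous acid 14, and its anion is methylated at C8 to give 15, which has no acidic C–H left and cannot react further. The closest known reaction type is the exhaustive C-methylation of phloroglucinol and its acyl derivatives to syncarpic-acid-type triketones, together with the nuclear C-methylation of 5,7-dihydroxyflavanones and chromones with MeI and NaOMe. No ring closes and no stereocentre is formed; C2, C4, C1' and C5' carry no acidic hydrogen under these conditions (C4–H sits on the α-substituent of the enone, not at a vinylogous position), so none should epimerise. The step needs C- over O-alkylation and C6/C8 over C4a attack: a hydrogen-bonded sodium phenoxide in methanol with the soft electrophile MeI favours carbon, and C4a is fully substituted and screened by the C4 isopropyl group. Because O1 is already an ether, only O5 and O7 can become carbonyls, which gives the C5/C7 dione with the C4a=C8a enol ether. Methyl ethers and any C4a-methylated dienone are expected as minor products and are removed by chromatography.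

**Compound list**
1 | 3,5-bis(benzyloxy)phenol | Oc1cc(OCc2ccccc2)cc(OCc2ccccc2)c1 | starting material
2 | paraformaldehyde (formaldehyde source) | C=O | starting material
3 | 3,5-bis(benzyloxy)-2-(hydroxymethyl)phenol (magnesium salt in the flask) | OCc1c(O)cc(OCc2ccccc2)cc1OCc1ccccc1 | intermediate
4 | 2,4-bis(benzyloxy)-6-hydroxybenzaldehyde | O=Cc1c(O)cc(OCc2ccccc2)cc1OCc1ccccc1 | intermediate
5 | isopropylmagnesium chloride | CC(C)[Mg]Cl | starting material
6 | rac-3,5-bis(benzyloxy)-2-(1-hydroxy-2-methylpropyl)phenol | CC(C)C(O)c1c(O)cc(OCc2ccccc2)cc1OCc1ccccc1 | intermediate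
7 | (1R,5R)-(+)-β-pinene | C=C1CC[C@@H]2C[C@H]1C2(C)C | starting material
8 | (E)-3,5-bis(benzyloxy)-6-(2-methylpropylidene)cyclohexa-2,4-dien-1-one (o-quinone methide) | CC(C)/C=C1/C(=O)C=C(OCc2ccccc2)C=C1OCc1ccccc1 | intermediate
9 | (2S,4R,1'S,5'R)-5,7-bis(benzyloxy)-4-isopropyl-6',6'-dimethylspiro[chromane-2,2'-bicyclo[3.1.1]heptane] | CC(C)[C@H]1C[C@]2(CC[C@@H]3C[C@H]2C3(C)C)Oc2cc(OCc3ccccc3)cc(OCc3ccccc3)c21 | intermediate
10 | (2S,4R,1'S,5'R)-4-isopropyl-6',6'-dimethylspiro[chromane-2,2'-bicyclo[3.1.1]heptane]-5,7-diol | CC(C)[C@H]1C[C@]2(CC[C@@H]3C[C@H]2C3(C)C)Oc2cc(O)cc(O)c21 | intermediate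
11 | iodomethane | CI | starting material
12 | 6-methyl derivative of diol 10 | CC(C)[C@H]1C[C@]2(CC[C@@H]3C[C@H]2C3(C)C)Oc2cc(O)c(C)c(O)c21 | intermediate
13 | 6,8-dimethyl derivative of diol 10 | CC(C)[C@H]1C[C@]2(CC[C@@H]3C[C@H]2C3(C)C)Oc2c(C)c(O)c(C)c(O)c21 | intermediate
14 | 7-hydroxy-6,6,8-trimethyl-5(6H)-one (dearomatised enol, same C2/C4/pinane configuration) | CC(C)[C@H]1C[C@]2(CC[C@@H]3C[C@H]2C3(C)C)OC2=C1C(=O)C(C)(C)C(O)=C2C | intermediate
15 | (2S,4R,1'S,5'R)-4-isopropyl-6,6,8,8,6',6'-hexamethyl-3,4-dihydrospiro[chromene-2,2'-bicyclo[3.1.1]heptane]-5,7(6H,8H)-dione | CC(C)[C@H]1C[C@]2(CC[C@@H]3C[C@H]2C3(C)C)OC2=C1C(=O)C(C)(C)C(=O)C2(C)C | target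

**Totals**
Total step count: 5. Longest linear sequence: 5 steps (1 → 4 → 6 → 9 → 10 → 15).

**Steps most likely to fail**

Step 5 (key step). The risk is that O-methylation competes with C-methylation and that alkylation occurs at the substituted C4a, so that material drains into methyl ethers and blocked dienones before all four methyl groups are in place. The fallback sets out from 7 and 11 and returns at 15; it installs the methyl groups on the best-precedented substrate before the pyran ring exists. Purchased 2',4',6'-trihydroxyacetophenone is methylated exhaustively with 11 and NaOMe in MeOH to 2-acetyl-3-hydroxy-4,4,6,6-tetramethylcyclohex-2-ene-1,5-dione F1. Hot aqueous HCl removes the acetyl group to give syncarpic acid F2. Knoevenagel condensation of F2 with isobutyraldehyde (pyrrolidine or proline, CH2Cl2) gives 2,2,4,4-tetramethyl-6-(2-methylpropylidene)cyclohexane-1,3,5-trione F3. Heating F3 with 7 in toluene should give 15 by the same oxa-Diels–Alder mode and alkene face as in step 3, with the C4 epimers separated.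

Step 3. The risk is that the o-quinone methide tautomerises by 1,5-hydrogen shift or self-condenses faster than the unactivated alkene traps it, and that endo/exo discrimination at C4 is weak. The fallback sets out from 7 and returns at 10; it builds the pyran ring without a cycloaddition and sets C4 by hydrogenation. Ozonolysis of 7 (O3, CH2Cl2–MeOH, −78 °C; Me2S) gives (1S,5R)-nopinone F4. Kabbe condensation of F4 with purchased 2'-hydroxy-4',6'-bis(benzyloxy)acetophenone (pyrrolidine, MeOH–toluene, heat) should give (2S,1'S,5'R)-5,7-bis(benzyloxy)-6',6'-dimethylspiro[chromane-2,2'-bicyclo[3.1.1]heptan]-4-one F5, the phenoxide closing by oxa-Michael addition anti to the gem-dimethyl bridge. Addition of i-PrMgCl/CeCl3 gives the tertiary benzylic alcohol F6. Mild dehydration (Burgess reagent or PPTS, warm toluene) gives the 4-isopropyl-2H-chromene F7. Hydrogenation over Pd/C should saturate C3=C4 from the face away from the C1' bridgehead, which places the isopropyl group cis to C1' (4R), and cleave both benzyl ethers in the same operation to give 10.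

Step 2. The risk is β-hydride reduction of the hindered, phenoxide-deactivated aldehyde instead of addition, and ionisation of the electron-rich benzylic alcohol during work-up. The fallback sets out from 1 and returns at 6; it forms the C4–C4a bond by a boron-templated ortho-hydroxyalkylation that needs no organometallic reagent. Compound 1, isobutyraldehyde and phenylboronic acid (cat. propionic acid, toluene, Dean–Stark) should give rac-5,7-bis(benzyloxy)-4-isopropyl-2-phenyl-4H-1,3,2-benzodioxaborin F8. Transesterification of F8 with propane-1,3-diol at room temperature releases 6 under neutral conditions.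

**Further compounds**
F1 | step 5 | 2-acetyl-3-hydroxy-4,4,6,6-tetramethylcyclohex-2-ene-1,5-dione (acetylsyncarpic acid, enol form) | CC(=O)C1=C(O)C(C)(C)C(=O)C(C)(C)C1=O
F2 | step 5 | syncarpic acid (2,2,4,4-tetramethylcyclohexane-1,3,5-trione) | CC1(C)C(=O)CC(=O)C(C)(C)C1=O
F3 | step 5 | 2,2,4,4-tetramethyl-6-(2-methylpropylidene)cyclohexane-1,3,5-trione | CC(C)C=C1C(=O)C(C)(C)C(=O)C(C)(C)C1=O
F4 | step 3 | (1S,5R)-6,6-dimethylbicyclo[3.1.1]heptan-2-one ((−)-nopinone) | O=C1CC[C@@H]2C[C@H]1C2(C)C
F5 | step 3 | (2S,1'S,5'R)-5,7-bis(benzyloxy)-6',6'-dimethylspiro[chromane-2,2'-bicyclo[3.1.1]heptan]-4-one | O=C1C[C@]2(CC[C@@H]3C[C@H]2C3(C)C)Oc2cc(OCc3ccccc3)cc(OCc3ccccc3)c21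
F6 | step 3 | (2S,1'S,5'R)-5,7-bis(benzyloxy)-4-isopropyl-6',6'-dimethylspiro[chromane-2,2'-bicyclo[3.1.1]heptan]-4-ol (C4 mixture) | CC(C)C1(O)C[C@]2(CC[C@@H]3C[C@H]2C3(C)C)Oc2cc(OCc3ccccc3)cc(OCc3ccccc3)c21
F7 | step 3 | (2S,1'S,5'R)-5,7-bis(benzyloxy)-4-isopropyl-6',6'-dimethylspiro[chromene-2,2'-bicyclo[3.1.1]heptane] | CC(C)C1=C[C@]2(CC[C@@H]3C[C@H]2C3(C)C)Oc2cc(OCc3ccccc3)cc(OCc3ccccc3)c21
F8 | step 2 | rac-5,7-bis(benzyloxy)-4-isopropyl-2-phenyl-4H-1,3,2-benzodioxaborin | CC(C)C1OB(c2ccccc2)Oc2cc(OCc3ccccc3)cc(OCc3ccccc3)c21
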